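**Conventions and one assumption.** Locants follow the daucane skeleton: C1 angular CMe, C2/C3 CH2, C4 C(OH)iPr, C5 ring-fusion CH, C6 and C10 angelate carbinols, C7 CH2, C8 C(OH)Me, C9 CHOH. α is the face that carries H5, β the face that carries the C1 methyl; in the daucane names the C1 methyl is β and, where C8 is sp3, its methyl is β. Assumption: the sense of induction of the copper catalyst in step 5 is fixed by assay, and the ligand antipode that gives (8aS)-10 is the one used.

## Analysis of the target

Target 24 is a daucane diester: a cyclopentane (C1–C5) trans-fused along C1–C5 to a cycloheptane (C1, C5–C10), with an angular methyl on C1, a tertiary isopropyl carbinol at C4, a tertiary methyl carbinol at C8, a free secondary hydroxyl at C9 and angelates on the secondary oxygens at C6 and C10. It has seven stereocentres (C1, C4, C5, C6, C8, C9, C10): H5 and the oxygens on C6, C8, C9 and C10 lie on the α face, while the C1 methyl, the C4 hydroxyl and the C8 methyl lie on the β face, so the C8/C9/C10 oxygens are all-cis and the C10 oxygen is trans to the neighbouring angular methyl. The sensitive groups are the two angelates (Z to E isomerisation with base, nucleophiles or long heating; acyl migration from O10 to the free O9), the two tertiary alcohols (elimination in strong acid) and, at the ketone stage, a β-hydroxy ketone open to retro-aldol cleavage. Three things make the synthesis hard: the quaternary C1 inside a trans ring fusion, the C10 carbinol whose oxygen must stand anti to the C1 methyl (a hydride that adds anti to that methyl gives the wrong epimer unless the other face is blocked more strongly), and the need to tell O9 apart from O6 and O10 among five hydroxyls. Because the fusion is trans, the C1 methyl and H5 are both axial on the seven-membered ring; a transannular C6/C9 bridge such as a 1,4-endoperoxide would make C5–C1–C10 the three-atom bridge of a bicyclo[3.2.2]nonene and push that axial methyl into the C7=C8 bridge, so the ring oxygens have to be put on one π-face at a time and not by a [4+2] oxygenation. The strategy rests on the six contiguous carbons C1, C10, C9, C8, C7 and C6: with oxygen on C10 next to C1 and the methyl on C8 three bonds from C1, they are the ring of a 2-methoxy-4-methylphenyl group (C1 ipso, C10 ortho with OMe, C8 para with Me). C5, which joins C1 to C6 and carries the C4 carbinol, is then a carbene carbon inserted into the arene C1–C6 bond, and C4 is the carbonyl of an aryl diazoketone.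

## Retrosynthetic reasoning

**24 ⇒ 23 ⇒ 20 + 21 (ester C–O bonds, ketal).** The two angelate C–O bonds are cut last because the Z-enoates survive neither hydride, base nor osmium chemistry. An isopropylidene ketal on O8/O9 leaves O6 and O10 as the only acylable hydroxyls of 20 (O4 is tertiary), so both esters form in one operation from 21. The ketal must come off in dilute acid, which the esters tolerate.

**20 ⇒ 19 (C10–H bond).** The C10 carbinol is cut back to the ketone 19 and not further, because the ketal already present on the adjacent cis-diol is the element that can force hydride to the β face. The forward reduction has to deliver H to the methyl-bearing face and give the all-cis 8,9,10 array.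

**19 ⇒ 18 ⇒ 17 (C8–O and C9–O bonds).** O8 and O9 are cis, so both C–O bonds are cut together as a cis-dihydroxylation of the C8=C9 enone 17. Leaving C10 as a carbonyl at this stage keeps an allylic oxygen from steering the osmium reagent, so only the axial C1 methyl, which sits under the β face of C9, decides the face. The ketal then masks the pair at once.

**17 ⇒ 16 ⇒ 15 (C6–O bond, C7–H bond).** The C6 oxygen and the C7 methylene are traced to the C6=C7 bond of dienone 15. An electrophilic epoxidation picks this bond because it is the one remote from the carbonyl, and palladium-catalysed hydrogenolysis of the allylic C7–O bond of 16 leaves O6 in place, makes C7 a methylene and restores the enone needed next.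

**15 ⇒ 14 ⇒ 12 + 13 (C1–CH3 bond).** The angular methyl is cut as the methylene of a cyclopropane spanning the C1=C10 enol ether of 12. The C4 hydroxyl can deliver that carbon (from 13) to the β face, which fixes C1 relative to C4 and leaves C5 untouched; acid opening of 14 then turns the methoxy-bearing carbon into the C10 ketone. An enolate methylation was not chosen: the open face of a ring-fusion enolate is the H5 face, and a later epimerisation at C5 would break the C4/C5 relationship.

**12 ⇒ 10 + 11 (C4–iPr bond).** The isopropyl group is added to the C4 ketone first, because this removes the acidity of H5 (α to the ketone and doubly allylic) before any other operation and uses C5 to set C4.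

**10 ⇒ 8 (C5–C1 and C5–C6 bonds; key disconnection).** Both rings are cut at C5. This returns the arene, which holds C1, C6–C10, the C8 methyl and the C10 oxygen, and a diazoketone chain C2–C5. The forward reaction must add the carbene to the unsubstituted ortho bond and set C5 by catalyst control.

**8 ⇒ 6 + 7 ⇒ 5 ⇒ 4 ⇒ 1 + 2.** The diazoketone comes from acid chloride 6 and 7; the acid 5 comes from 1 by a two-carbon homologation with 2 and hydrogenation. These are four routine steps, so the risk sits in step 5.

## Alternatives that were turned down

**Alternative 1:** The seven-membered ring is cut at C7–C8 and C1–C10, into a three-carbon unit C8–C10 and a diene C7=C6–C5=C1 that already carries the cyclopentane. In the forward step the dirhodium carbene from vinyl diazoester A2 cyclopropanates the terminal C6=C7 bond of siloxydiene A3, and the cis-divinylcyclopropane rearranges (Cope, boat transition state) to the bicyclic bis(silyl enol ether) A1.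
- For it: it is convergent, it makes the quaternary C1 in the ring-forming event under control of a chiral dirhodium carboxylate, and C6 and C9 arrive oxygenated.
- Against it: C8 carries an ester where a methyl is needed, C10 arrives as CH2 and must later be oxidised next to the quaternary centre with the oxygen anti to the methyl, and C5 is sp2 in A1 so H5 must be set afterwards. A3 needs its own enantioselective synthesis, and its C4 centre lies three atoms from the reacting C6=C7 bond, so it cannot be trusted to relay to C1. The Cope step must also bring a fully substituted alkene terminus into the boat.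
- Comparison: it is stronger on convergence and on direct construction of C1. The chosen route offers in its place a four-step precursor 8 in which all ring carbons, the C8 methyl and the C10 oxygen are already present, and it sets C1 by a hydroxyl-directed delivery from the adjacent C4 centre.

**Alternative 2:** The bonds C1–C5 and C9–C10 are cut, with a temporary C5–O–C9 bridge. In the forward step base removes acetate from acetoxypyranone A5, and the resulting oxidopyrylium adds across the tethered Z enol ether to give the cyclopentane-fused oxa-bridged cycloheptenone A4.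
- For it: one step forms both rings and the C1, C5, C9 and C10 centres, and the enol ether geometry fixes the C1-methyl/C10-oxygen relationship. On that point it is stronger than the chosen route, which has to win this relationship in step 13. The C8 methyl and a C6 carbonyl are also in place.
- Against it: A5 is a long linear target (an enantiopure, fully substituted C4 carbinol next to the pyranone and a geometrically pure enol ether). The C5–O bond must later be cleaved reductively and C5 protonated on the α face, which the C6 enolate does not guarantee. The pyrylium terminus is also flanked by the quaternary C4.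
- Comparison: it is richer in stereochemical information per step. The chosen route offers a far shorter way to its key precursor and no bridge to dismantle.

**Alternative 3:** Only the C1–C5 bond of the cyclopentane is cut. In the forward step the rhodium carbene of diazo keto ester A7, made from (R)-citronellol A8, inserts into the tertiary C1–H bond with retention to give cyclopentanone A6.
- For it: the absolute configuration of the quaternary C1 comes from the chiral pool by a very dependable reaction, no chiral catalyst is needed, and the C4 ketone is ready for the isopropyl group. In certainty of the key step it is stronger than the chosen route.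
- Against it: the step makes one ring and one C–C bond. The whole seven-membered ring (C7, C8 and the closure) and its four oxygenated centres are still to be built from an unfunctionalised C9–C10 chain, so the linear sequence should be markedly longer.
- Comparison: the chosen route accepts more risk in one step and in return delivers both rings and the full ring skeleton at once.

Key step: step 5

## Route

Step 1
Reactants: 1 2-methoxy-4-methylbenzaldehyde; 2 malonic acid
Product: 4 (E)-3-(2-methoxy-4-methylphenyl)prop-2-enoic acid, via 2-(2-methoxy-4-methylbenzylidene)malonic acid 3 (not isolated)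
Conditions: pyridine, piperidine (cat.), 100 °C
Reagents that add atoms: malonic acid, OC(=O)CC(=O)O
Why: Knoevenagel condensation in the Doebner modification; the arylidene malonic acid loses CO2 in hot pyridine and the E acid should form under thermodynamic control.

Step 2
Reactants: 4 (E)-3-(2-methoxy-4-methylphenyl)prop-2-enoic acid
Product: 5 3-(2-methoxy-4-methylphenyl)propanoic acid
Conditions: H2 (1 atm), palladium on carbon (Pd/C, 10 %), EtOAc, rt
Reagents that add atoms: none
Why: Heterogeneous hydrogenation of the cinnamic acid double bond; the arene and the methyl ether are inert under these conditions.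

Step 3
Reactants: 5 3-(2-methoxy-4-methylphenyl)propanoic acid
Product: 6 3-(2-methoxy-4-methylphenyl)propanoyl chloride
Conditions: (COCl)2, DMF (cat.), CH2Cl2, 0 °C to rt; used crude
Reagents that add atoms: oxalyl chloride, O=C(Cl)C(=O)Cl
Why: Acid chloride formation through the Vilsmeier chloroiminium ion; all by-products are gases.

Step 4
Reactants: 6 3-(2-methoxy-4-methylphenyl)propanoyl chloride; 7 (trimethylsilyl)diazomethane
Product: 8 1-diazo-4-(2-methoxy-4-methylphenyl)butan-2-one
Conditions: Me3SiCHN2 (2.2 equiv), THF/MeCN (1:1), 0 °C to rt
Reagents that add atoms: (trimethylsilyl)diazomethane, C[Si](C)(C)C=[N+]=[N-]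
Why: Acylation of the diazoalkane as in the first stage of an Arndt–Eistert homologation; silicon leaves as Me3SiCl and the acceptor-substituted diazoketone is stable to chromatography.

Step 5
Reactants: 8 1-diazo-4-(2-methoxy-4-methylphenyl)butan-2-one
Product: 10 (8aS)-4-methoxy-6-methyl-3,8a-dihydroazulen-1(2H)-one, via norcaradiene valence isomer 9 (not isolated)
Conditions: [Cu(MeCN)4]PF6 (5 mol %), 2,2'-(propane-2,2-diyl)bis[(4S)-4-tert-butyl-4,5-dihydro-1,3-oxazole] (6 mol %), NaB[3,5-(CF3)2C6H3]4 (6 mol %), CH2Cl2, 40 °C, slow addition of 8; cold filtration through neutral alumina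
Reagents that add atoms: none
Why: Monovalent copper bound to the bis(oxazoline) takes N2 out of 8 and gives an electrophilic copper carbene at C5. The carbene adds across the ipso/ortho π-bond C1–C6 of the arene to give norcaradiene 9, which opens by disrotatory 6π electrocyclisation to cycloheptatriene 10; the closest known reaction type is the enantioselective intramolecular Buchner reaction of 1-diazo-4-arylbutan-2-ones to azulenones under copper bis(oxazoline) catalysis. The five-membered ring closes by bonding the carbene carbon to the ipso carbon (C5–C1), the three-atom tether allowing only the fused bicyclo[3.1.0] mode, and the seven-membered ring is the benzene ring enlarged by C5 when the C1–C6 σ-bond of 9 breaks. The one stereocentre that survives, C5, is set in the cyclopropanation by the C2-symmetric ligand, which distinguishes the two enantiotopic approaches of the carbene to the arene, and C5 keeps its four substituents through the ring opening. The step needs site selectivity for C1–C6 over C1–C10: the C1–C10 bond is fully substituted and carries the methoxy group, so addition there is sterically disfavoured. C6 is meta to both donor groups, which should hold back the competing aromatic substitution to a 2-tetralone, while the ortho methoxy and para methyl groups raise the electron density at the ipso carbon where bonding starts. Because H5 of 10 is α to the ketone and doubly allylic, 10 is kept cold and free of acid or base and is taken at once into step 6.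

Step 6
Reactants: 10 (8aS)-4-methoxy-6-methyl-3,8a-dihydroazulen-1(2H)-one; 11 isopropylmagnesium chloride
Product: 12 (1S,8aS)-4-methoxy-6-methyl-1-(propan-2-yl)-1,2,3,8a-tetrahydroazulen-1-ol (4β-hydroxy, 5α-H)
Conditions: CeCl3 (anhydrous, 1.5 equiv), iPrMgCl (1.5 equiv), THF, −78 °C; pH 7 buffer
Reagents that add atoms: isopropylmagnesium chloride, CC(C)[Mg]Cl
Why: Organocerium 1,2-addition (Imamoto conditions), which should outrun enolisation at C5; the nucleophile enters the C4 carbonyl from the face of H5, away from C6 and the folded seven-membered ring (the exo face of the bicyclo[3.1.0]hexanone in the norcaradiene form), so isopropyl ends cis to H5 and the hydroxyl β.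

Step 7
Reactants: 12 (1S,8aS)-4-methoxy-6-methyl-1-(propan-2-yl)-1,2,3,8a-tetrahydroazulen-1-ol; 13 diiodomethane
Product: 14 1,10-methano adduct of 12 (CH2 bridge on the β face of C1 and C10; 10α-methoxy; 4β-hydroxy; 5α-H)
Conditions: Et2Zn (2.5 equiv), CH2I2 (2.5 equiv), CH2Cl2, −20 to 0 °C
Reagents that add atoms: diiodomethane, ICI
Why: Simmons–Smith cyclopropanation (Furukawa variant); the enol ether C1=C10 is the most electron-rich of the three double bonds, and the zinc alkoxide of the homoallylic C4 hydroxyl should deliver the methylene to its β face, which sets C1 (future methyl cis to O4, trans to H5) and C10 without touching C5.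

Step 8
Reactants: 14 1,10-methano adduct of 12
Product: 15 4β-hydroxy-5αH-dauca-6,8-dien-10-one (1β-methyl, trans ring fusion)
Conditions: 1 M HCl, THF, 0 °C to rt
Reagents that add atoms: water, O
Why: Acid-induced opening of an alkoxycyclopropane: protonation at the unsubstituted methylene breaks the C10–CH2 bond and gives an oxocarbenium ion stabilised by the diene, hydrolysis of which gives the C10 ketone; the methylene becomes the C1 methyl with the C1 configuration unchanged.

Step 9
Reactants: 15 4β-hydroxy-5αH-dauca-6,8-dien-10-one
Product: 16 6α,7α-epoxy-4β-hydroxy-5αH-dauc-8-en-10-one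
Conditions: dimethyldioxirane (1.1 equiv), acetone, 0 °C
Reagents that add atoms: dimethyldioxirane, CC1(C)OO1
Why: Electrophilic epoxidation of a 2,4-dienone goes to the γ,δ double bond C6=C7, away from the carbonyl; the oxidant should come from the α face beside axial H5, because C1 and its axial methyl lie under the β face.

Step 10
Reactants: 16 6α,7α-epoxy-4β-hydroxy-5αH-dauc-8-en-10-one
Product: 17 4β,6α-dihydroxy-5αH-dauc-8-en-10-one
Conditions: Pd2(dba)3·CHCl3 (dba = dibenzylideneacetone, 2.5 mol %), nBu3P (10 mol %), HCO2H (5 equiv), Et3N (2 equiv), dioxane, rt
Reagents that add atoms: none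
Why: Tsuji-type hydrogenolysis of an alkenyl oxirane: zerovalent palladium opens the allylic C7–O bond, formate supplies a palladium hydride and hydrogen is delivered to C7, which restores the conjugated enone; the C6–O bond is not touched, so the 6α configuration is kept.

Step 11
Reactants: 17 4β,6α-dihydroxy-5αH-dauc-8-en-10-one
Product: 18 4β,6α,8α,9α-tetrahydroxy-5αH-daucan-10-one
Conditions: OsO4 (5 mol %), N-methylmorpholine N-oxide (1.5 equiv), citric acid (1 equiv), tBuOH/H2O (1:1), rt
Reagents that add atoms: N-methylmorpholine N-oxide, C[N+]1([O-])CCOCC1; water, O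
Why: Catalytic cis-dihydroxylation (Upjohn conditions with an acid additive for the electron-poor enone); the axial C1 methyl sits under the β face of C9 and the ring carbons C1 and C6 fold to β, so the osmium reagent should add from α and set the 8α,9α-diol.

Step 12
Reactants: 18 4β,6α,8α,9α-tetrahydroxy-5αH-daucan-10-one
Product: 19 4β,6α-dihydroxy-8α,9α-(isopropylidenedioxy)-5αH-daucan-10-one
Conditions: 2,2-dimethoxypropane (3 equiv), pyridinium p-toluenesulfonate (cat.), acetone, rt
Reagents that add atoms: 2,2-dimethoxypropane, COC(C)(C)OC
Why: Ketalisation of the only cis-1,2-diol (O8/O9); it removes the β-hydroxy ketone that could undergo retro-aldol cleavage and separates O9 from O6 and O10.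

Step 13
Reactants: 19 4β,6α-dihydroxy-8α,9α-(isopropylidenedioxy)-5αH-daucan-10-one
Product: 20 8α,9α-(isopropylidenedioxy)-5αH-daucane-4β,6α,10α-triol
Conditions: NaBH4 (2 equiv), MeOH, 0 °C
Reagents that add atoms: none
Why: Hydride reduction anti to a cis-fused dioxolane next to the carbonyl: with the C8–C9 torsion held near zero by the ketal, the α face of C10 carries O9, the axial O8 with the endo ketal methyl and the nearly perpendicular C1–C5 bond, whereas the C1 methyl is swung away from the β trajectory, so hydride should enter from β and give the 10α alcohol.

Step 14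
Reactants: 20 8α,9α-(isopropylidenedioxy)-5αH-daucane-4β,6α,10α-triol; 21 angelic acid ((Z)-2-methylbut-2-enoic acid)
Product: 23 6α,10α-bis(angeloyloxy)-8α,9α-(isopropylidenedioxy)-5αH-daucan-4β-ol, via 6-O-angeloyl monoester 22 (not isolated)
Conditions: angelic acid (4 equiv), 2,4,6-trichlorobenzoyl chloride (4 equiv), Et3N (4.4 equiv), toluene, rt; then 20, 80 °C
Reagents that add atoms: angelic acid, C/C=C(/C)C(=O)O
Why: Acylation through the mixed 2,4,6-trichlorobenzoic anhydride without a nucleophilic catalyst (Yamaguchi-type), a protocol that keeps the Z geometry; the less hindered O6 should react first and O10 second, the tertiary O4 not at all.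

Step 15
Reactants: 23 6α,10α-bis(angeloyloxy)-8α,9α-(isopropylidenedioxy)-5αH-daucan-4β-ol
Product: 24 6α,10α-bis(angeloyloxy)-5αH-daucane-4β,8α,9α-triol (CNP0194216.1)
Conditions: AcOH/H2O (4:1), 40 °C
Reagents that add atoms: none
Why: Acid hydrolysis of the isopropylidene ketal; in the absence of base neither Z to E isomerisation of the angelates nor acyl migration to O9 is expected, and dilute acetic acid should spare the tertiary alcohols.

## Compound list

1 | 2-methoxy-4-methylbenzaldehyde | COc1cc(C)ccc1C=O | starting material
2 | malonic acid | OC(=O)CC(=O)O | starting material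
3 | 2-(2-methoxy-4-methylbenzylidene)malonic acid | COc1cc(C)ccc1C=C(C(=O)O)C(=O)O | intermediate (not isolated)
4 | (E)-3-(2-methoxy-4-methylphenyl)prop-2-enoic acid | COc1cc(C)ccc1/C=C/C(=O)O | intermediate
5 | 3-(2-methoxy-4-methylphenyl)propanoic acid | COc1cc(C)ccc1CCC(=O)O | intermediate
6 | 3-(2-methoxy-4-methylphenyl)propanoyl chloride | COc1cc(C)ccc1CCC(=O)Cl | intermediate
7 | (trimethylsilyl)diazomethane | C[Si](C)(C)C=[N+]=[N-] | starting material
8 | 1-diazo-4-(2-methoxy-4-methylphenyl)butan-2-one | COc1cc(C)ccc1CCC(=O)C=[N+]=[N-] | intermediate
9 | norcaradiene valence isomer of 10 (cyclopropane C1–C5–C6, H5 and H6 trans) | O=C1CC[C@]23C(OC)=CC(C)=C[C@H]2[C@H]13 | intermediate (not isolated)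
10 | (8aS)-4-methoxy-6-methyl-3,8a-dihydroazulen-1(2H)-one | O=C1CCC2=C(OC)C=C(C)C=C[C@H]12 | intermediate
11 | isopropylmagnesium chloride | CC(C)[Mg]Cl | starting material
12 | (1S,8aS)-4-methoxy-6-methyl-1-(propan-2-yl)-1,2,3,8a-tetrahydroazulen-1-ol | C1=CC(C)=CC(OC)=C2CC[C@](O)(C(C)C)[C@@H]12 | intermediate
13 | diiodomethane | ICI | starting material
14 | 1,10-methano adduct of 12 (CH2 on the β face, 10α-methoxy) | C1=CC(C)=C[C@@]3(OC)C[C@@]23CC[C@](O)(C(C)C)[C@@H]12 | intermediate
15 | 4β-hydroxy-5αH-dauca-6,8-dien-10-one | C1=CC(C)=CC(=O)[C@]2(C)CC[C@](O)(C(C)C)[C@@H]12 | intermediate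
16 | 6α,7α-epoxy-4β-hydroxy-5αH-dauc-8-en-10-one | O3[C@@H]1[C@H]3C(C)=CC(=O)[C@]2(C)CC[C@](O)(C(C)C)[C@@H]12 | intermediate
17 | 4β,6α-dihydroxy-5αH-dauc-8-en-10-one | O[C@@H]1CC(C)=CC(=O)[C@]2(C)CC[C@](O)(C(C)C)[C@@H]12 | intermediate
18 | 4β,6α,8α,9α-tetrahydroxy-5αH-daucan-10-one | O[C@@H]1C[C@](C)(O)[C@H](O)C(=O)[C@]2(C)CC[C@](O)(C(C)C)[C@@H]12 | intermediate
19 | 4β,6α-dihydroxy-8α,9α-(isopropylidenedioxy)-5αH-daucan-10-one | O[C@@H]1C[C@](C)(OC3(C)C)[C@H](O3)C(=O)[C@]2(C)CC[C@](O)(C(C)C)[C@@H]12 | intermediate
20 | 8α,9α-(isopropylidenedioxy)-5αH-daucane-4β,6α,10α-triol | O[C@@H]1C[C@](C)(OC3(C)C)[C@H](O3)[C@H](O)[C@]2(C)CC[C@](O)(C(C)C)[C@@H]12 | intermediate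
21 | angelic acid, (Z)-2-methylbut-2-enoic acid | C/C=C(/C)C(=O)O | starting material
22 | 6α-angeloyloxy-8α,9α-(isopropylidenedioxy)-5αH-daucane-4β,10α-diol | C/C=C(/C)C(=O)O[C@@H]1C[C@](C)(OC3(C)C)[C@H](O3)[C@H](O)[C@]2(C)CC[C@](O)(C(C)C)[C@@H]12 | intermediate (not isolated)
23 | 6α,10α-bis(angeloyloxy)-8α,9α-(isopropylidenedioxy)-5αH-daucan-4β-ol | C/C=C(/C)C(=O)O[C@@H]1C[C@](C)(OC3(C)C)[C@H](O3)[C@H](OC(=O)/C(C)=C\C)[C@]2(C)CC[C@](O)(C(C)C)[C@@H]12 | intermediate
24 | 6α,10α-bis(angeloyloxy)-5αH-daucane-4β,8α,9α-triol (CNP0194216.1) | C/C=C(/C)C(=O)O[C@@H]1C[C@](C)(O)[C@H](O)[C@H](OC(=O)/C(C)=C\C)[C@]2(C)CC[C@](O)(C(C)C)[C@@H]12 | target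

## Step count and least certain steps

Total step count: 15. Longest linear sequence: 15 steps (1 to 24).

**Step 5 (key step).** The most likely failure is incomplete enantiocontrol in the carbene addition, made worse by enolisation at C5 of the product during isolation; aromatic substitution to a tetralone and addition at the methoxy-bearing bond are lesser risks. The fallback gives up asymmetric catalysis and resolves instead. It sets out from 8: dirhodium tetraacetate, Rh2(OAc)4 (1 mol %, CH2Cl2, rt), should give the racemic azulenone, that is 10 together with its mirror image (8aR)-4-methoxy-6-methyl-3,8a-dihydroazulen-1(2H)-one F1. The conditions of step 6 convert the pair into 12 and its mirror image (1R,8aR)-4-methoxy-6-methyl-1-(propan-2-yl)-1,2,3,8a-tetrahydroazulen-1-ol F2, which are separated by preparative chromatography on an amylose tris(3,5-dimethylphenylcarbamate) phase. The fallback returns to the route at 12.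

**Step 7.** The likely failures are competing cyclopropanation of the C6=C7 bond, which is also homoallylic to the zinc alkoxide, and delivery to the wrong face if the alkoxide does not direct.

**Step 13.** The likely failure is attack of hydride from the α face, anti to the C1 methyl, which would give the 10β alcohol. The fallback inverts that carbinol by substitution. It sets out from 19 by way of the epimer 8α,9α-(isopropylidenedioxy)-5αH-daucane-4β,6α,10β-triol F3.
- The less hindered O6 is acylated under the conditions of step 14 (1.2 equiv of the mixed anhydride, 60 °C) to give 6α-angeloyloxy-8α,9α-(isopropylidenedioxy)-5αH-daucane-4β,10β-diol F4.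
- Mitsunobu reaction with chloroacetic acid (PPh3, diisopropyl azodicarboxylate, toluene, rt to 50 °C) should invert C10 and give the 10α-chloroacetate of the 6-angelate F5. Elimination is excluded because C1 is quaternary and H9 is cis to the leaving group, and the carboxylate enters on the α trajectory.
- Thiourea with NaHCO3 in EtOH removes the chloroacetyl group selectively.

The fallback returns to the route at 22, which is esterified at O10 under the conditions of step 14 to give 23.

**Step 10.** The likely failure is slow ionisation of the vinyl epoxide, because the β face of the allyl unit near C9 is screened by the C1 methyl, with isomerisation of the epoxide to a carbonyl compound taking over. The fallback opens the epoxide by electron transfer. It sets out from 16: SmI2 (2.2 equiv, THF/MeOH, −78 °C) reduces the enone, the C7–O bond breaks, and protonation at C9 gives the deconjugated 4β,6α-dihydroxy-5αH-dauc-7-en-10-one F6. A catalytic amount of 1,8-diazabicyclo[5.4.0]undec-7-ene in CH2Cl2 moves the double bond back into conjugation. The fallback returns to the route at 17.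

**Step 14.** The likely failure is incomplete acylation of the axial, doubly flanked 10α hydroxyl, with Z to E isomerisation of the angelate setting in when the reaction is forced. The fallback builds the Z-enoates on the substrate. It sets out from 20: both secondary hydroxyls are esterified with 2-[bis(2,2,2-trifluoroethoxy)phosphoryl]propanoic acid (dicyclohexylcarbodiimide, 4-dimethylaminopyridine, CH2Cl2) to give the 6,10-bis(phosphonopropanoate) of 20 F7. Still–Gennari olefination with acetaldehyde (KN(SiMe3)2, 18-crown-6, THF, −78 °C) then forms the two (Z)-2-methylbut-2-enoates. The fallback returns to the route at 23.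

Further compounds
F1 | step 5 | (8aR)-4-methoxy-6-methyl-3,8a-dihydroazulen-1(2H)-one | O=C1CCC2=C(OC)C=C(C)C=C[C@@H]12
F2 | step 5 | (1R,8aR)-4-methoxy-6-methyl-1-(propan-2-yl)-1,2,3,8a-tetrahydroazulen-1-ol | C1=CC(C)=CC(OC)=C2CC[C@@](O)(C(C)C)[C@H]12
F3 | step 13 | 8α,9α-(isopropylidenedioxy)-5αH-daucane-4β,6α,10β-triol | O[C@@H]1C[C@](C)(OC3(C)C)[C@H](O3)[C@@H](O)[C@]2(C)CC[C@](O)(C(C)C)[C@@H]12
F4 | step 13 | 6α-angeloyloxy-8α,9α-(isopropylidenedioxy)-5αH-daucane-4β,10β-diol | C/C=C(/C)C(=O)O[C@@H]1C[C@](C)(OC3(C)C)[C@H](O3)[C@@H](O)[C@]2(C)CC[C@](O)(C(C)C)[C@@H]12
F5 | step 13 | 6α-angeloyloxy-10α-(chloroacetoxy)-8α,9α-(isopropylidenedioxy)-5αH-daucan-4β-ol | C/C=C(/C)C(=O)O[C@@H]1C[C@](C)(OC3(C)C)[C@H](O3)[C@H](OC(=O)CCl)[C@]2(C)CC[C@](O)(C(C)C)[C@@H]12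
F6 | step 10 | 4β,6α-dihydroxy-5αH-dauc-7-en-10-one | O[C@@H]1C=C(C)CC(=O)[C@]2(C)CC[C@](O)(C(C)C)[C@@H]12
F7 | step 14 | 6α,10α-bis{2-[bis(2,2,2-trifluoroethoxy)phosphoryl]propanoyloxy}-8α,9α-(isopropylidenedioxy)-5αH-daucan-4β-ol | CC(C(=O)O[C@@H]1C[C@](C)(OC3(C)C)[C@H](O3)[C@H](OC(=O)C(C)P(=O)(OCC(F)(F)F)OCC(F)(F)F)[C@]2(C)CC[C@](O)(C(C)C)[C@@H]12)P(=O)(OCC(F)(F)F)OCC(F)(F)F
A1 | alternative 1 | bicyclo[5.3.0]decadiene bis(silyl enol ether) with the C8 methyl ester | COC(=O)C1=C(O[Si](C)(C)C(C)(C)C)C[C@]2(C)CC[C@](O[Si](CC)(CC)CC)(C(C)C)C2=C(O[Si](C)(C)C(C)(C)C)C1
A2 | alternative 1 | methyl 3-(tert-butyldimethylsilyloxy)-2-diazobut-3-enoate | COC(=O)C(=[N+]=[N-])C(=C)O[Si](C)(C)C(C)(C)C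
A3 | alternative 1 | 1-[1-(tert-butyldimethylsilyloxy)vinyl]-2-methyl-5-(propan-2-yl)-5-(triethylsilyloxy)cyclopent-1-ene | C=C(O[Si](C)(C)C(C)(C)C)C1=C(C)CC[C@]1(O[Si](CC)(CC)CC)C(C)C
A4 | alternative 2 | cyclopentane-fused 8-oxabicyclo[3.2.1]octenone with the C5–O–C9 bridge | O=C1C=C(C)[C@H]2[C@H](OCc4ccccc4)[C@]3(C)CC[C@](O[Si](CC)(CC)CC)(C(C)C)[C@@]13O2
A5 | alternative 2 | 6-acetoxy-5-methyl-2H-pyran-3(6H)-one carrying at C2 the C4–C1 tether with the Z benzyl enol ether | CC(=O)OC1OC(C(=O)C=C1C)[C@@](O[Si](CC)(CC)CC)(C(C)C)CC/C(C)=C\OCc1ccccc1
A6 | alternative 3 | methyl 2-methyl-2-[2-(tert-butyldimethylsilyloxy)ethyl]-5-oxocyclopentanecarboxylate | COC(=O)[C@@H]1C(=O)CC[C@@]1(C)CCO[Si](C)(C)C(C)(C)C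
A7 | alternative 3 | methyl (6R)-8-(tert-butyldimethylsilyloxy)-2-diazo-6-methyl-3-oxooctanoate | COC(=O)C(=[N+]=[N-])C(=O)CC[C@@H](C)CCO[Si](C)(C)C(C)(C)C
A8 | alternative 3 | (R)-citronellol | C[C@H](CCC=C(C)C)CCO
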